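I could not read the value at 12 d off the earlier runs, for none of them went past 6.00 d.

| flask | starting material | remark | time |
|---|---|---|---|
| north | 0.23 M | run made earlier |  |
| south-east | 0.42 M | run made earlier |  |
| east | 0.76 M | run made earlier |  |
| green | 0.20 M |  | 12 d |
| violet | 0.40 M |  | 12 d |
| teal | 0.80 M |  | 12 d |

- north (time / d: target / %): 0.500: 12.7; 0.833: 29.3; 1.67: 58.1; 3.00: 72.1; 6.00: 73.8
- south-east (time / d: target / %): 0.500: 11.9; 0.833: 28.5; 1.67: 58.9; 3.00: 71.0; 6.00: 73.6
- east (time / d: target / %): 0.500: 11.3; 0.833: 28.8; 1.67: 58.4; 3.00: 70.9; 6.00: 73.4

(standard deviation of a reading: 0.5 percentage points)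

- amount of target at the end, in percent of the starting material charged for green, violet, teal, in this order
- the shape of the row from first to last (hardly changes / rises, then falls / falls, then rises / falls all the way / rises all the way)

- the numbers in the tables scatter by 0.5 percentage points (one standard deviation)
- "hardly changes" means that all values lie within two and a half points (for a concentration: within two and a half percent of the largest)

At 6.00 d the runs read 73.4% to 73.8% of target, over c(starting material) from 0.23 M to 0.76 M, so I treated them as one curve and averaged them. Their mean level was 73.6%.

I needed two times. The first was the gap half-life, the time in which the distance to the level halves; the usual word is a relaxation half-life. The mean gap fell from 15 percentage points at 1.67 d to 2.3 points at 3.00 d, so I read 0.486 d. The second was the stretch from the last reading to the asked time, 6.00 d. This stretch was far longer than the gap half-life, by 12.4 half-lives. I therefore committed to about 73.6% in each of the three flasks, a flat row, provided no slower loss of target appeared after 6.00 d.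

The forecast gave 74%, 74% and 74%, a row that hardly changes, a little above my level: “All three concentrations should give about the same value”.

The flask gave 73.9%, 73.9% and 73.9%, a row that hardly changes.

intermediate B ⇌ target (K = 3.00, k = 1.60 × 10⁻⁵ s⁻¹); intermediate A ⇌ intermediate B (K = 17.0, k = 2.50 × 10⁻⁵ s⁻¹); starting material → intermediate A (k = 7.00 × 10⁻⁵ s⁻¹) In green at 12.0 d, 24.6% of the charge stood as intermediate B beside 73.9% of target. Across the 12.4 gap half-lives between 6.00 d and 12.0 d, teal read 73.9% and then 73.9%. Going on to 120 d added 222 gap half-lives, and teal still held 73.9% of target.

The data are calculated on assumed constants, noise included.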